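A small charge of 10 mM free monomer on Monday was my guide before I put twice as much into the flask, and the decision was whether the initiator could stay at 0.20 mM.

| flask | free monomer | initiator | remark | time |
|---|---|---|---|---|
| Monday's | 10 mM (fed, over 5.0 h) | 0.20 mM | run made earlier |  |
| flask | 20 mM (fed, over 5.0 h) | 0.20 mM |  | 6.0 d |

Monday's run (percent of the free monomer charged)

| time / h | free monomer / % | monomer in chains / % |
|---|---|---|
| 2.50 | 16 | 3 |
| 4.00 | 19 | 9 |
| 5.00 | 17 | 11 |
| 8.00 | 6 | 21 |
| 12.0 | 5 | 31 |
| 20.0 | 0 | 42 |
| 30.0 | 1 | 48 |

(standard deviation of a reading: 2 percentage points)

- percentages count the whole charge, also what has not yet gone in
- the reaction counts as stopped when no species that holds the free monomer changes by six tenths of a point or more over the second half of the time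
- a reading of free monomer is of its free form alone

1. at 6.0 d, what has stopped the reaction, if anything has (no working catalyst is left / it is still moving / forward and back rates have come level / all of the free monomer has reacted)
2. share of the free monomer used up at 6.0 d
3. monomer in chains at 6.0 d, in percent of the free monomer charged
4. amount of monomer in chains if the flask were left three thousand times as long, in percent of the free monomer charged

I reckoned with what was left, not with what was made. When Monday's feed ended at 5.00 h, 72.0% of the charge read as neither free monomer nor chains. At 30.0 h that unseen part was still 51.0%, so some of it had come back and some perhaps never would. Monday's last reading gives 0.923 for the chain odds, monomer in chains over the charge not in chains; it is a reading, and one still climbing.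

Suppose the chain step is first order in free monomer and the loss second order. Then, at fixed initiator, the flask's larger charge leaves the odds at half of Monday's, 0.462, which means 31.6% in chains. If the odds held, the flask would give Monday's 48%. I committed to that range and kept the initiator, since even the low end justified the run. I expected free monomer to be used up by 6.0 d, which is 4.80 times Monday's last time, when it already read 1%.

The forecast named no working catalyst is left, with 99.5% used up, 52% in chains and 53% in the long run, holding that “doubling the monomer should leave percentages about the same”.

The flask gave this outcome: all of the free monomer has reacted, with 100% used up, 46.4% in chains at 6.0 d and 46.4% in the long run.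

    free monomer ⇌ dormant form (K = 3.60, k = 0.0153 min⁻¹)
    free monomer + initiator → living end + monomer in chains (k = 0.976 M⁻¹ min⁻¹)
    free monomer + living end → monomer in chains + living end, rate k3*[living end]*[free monomer] (k = 82.1 M⁻¹ min⁻¹)
    free monomer → decomposition product (k = 3.70 × 10⁻⁵ min⁻¹)
    2 free monomer → self-condensation product (k = 2.74 M⁻¹ min⁻¹)

The flask's chain odds came to 0.867, higher than my low end and close to Monday's 0.923. At 0.336 d, free monomer went into chains 2.3 times as fast as into self-condensation product, a ratio of that moment. Yet at the end of the feed, 0.208 d, the flask already held 42.4% as self-condensation product against 14.8% in chains. The neighbour charged with 0.80 mM of initiator ended at 70.4% in chains, chain odds 2.38.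

Readings and results come from a simulation for an exercise; noise was put on by code.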